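By 6.00 h the cedar run has turned 15.4% of its J into E and the oak run 5.3%, both on traces of Q. My first estimate for the flask is the plainest: double the Q, double the rate.

| flask | J | Q | remark |
|---|---|---|---|
| oak | 20 mM | 0.013 mol% | run made earlier |
| cedar | 20 mM | 0.03 mol% | run made earlier |
| ash | 10 mM | 0.02 mol% | run made earlier |
| flask | 20 mM | 0.02 mol% |  |

| run | time / h | E / % | J / % |
|---|---|---|---|
| oak | 0.500 | 0.9 | 101.0 |
| oak | 0.833 | 0 | 97.3 |
| oak | 1.50 | 1.9 | 101.3 |
| oak | 3.00 | 0.3 | 99.1 |
| oak | 6.00 | 5.3 | 94.5 |
| cedar | 1.33 | 0.6 | 97.7 |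
| cedar | 2.50 | 2.7 | 98.0 |
| cedar | 4.00 | 7.0 | 92.9 |
| cedar | 5.00 | 10.4 | 89.7 |
| cedar | 6.00 | 15.4 | 86.2 |
| ash | 1.33 | 0 | 98.8 |
| ash | 2.50 | 0.3 | 97.6 |
| ash | 4.00 | 4.6 | 95.6 |
| ash | 5.00 | 7.1 | 92.1 |
| ash | 6.00 | 10.4 | 91.0 |

(scatter of a reading: 1 percentage point)

- factor on the rate of making E when 30% of the J are converted if Q is charged twice over
- factor on the rate when 30% of the J are converted if Q is charged at 0.1 mol% instead

But the questions fix the conversion, not the time, and the amounts climb after a slow start, an induction period. From 2.50 h to 6.00 h, cedar's E grows as time to the power 1.99, so I take E as a square of time. The rate then grows with time, and a flask with more Q reaches the same conversion earlier, while its rate is still lower. Putting that earlier arrival back into the first answer turns the factor on the rate into the square root of the factor on E at fixed time, which is 1.41 if E follows Q in simple proportion.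

That proportion is doubtful too. Between oak and cedar at 6.00 h, E answers to the loading with power 1.28. This gives the loading exponent, the power of the Q charge to which the rate at fixed conversion answers, 0.638. It is a soft reading, since it rests on the one oak value 5.3%, which carries a scatter of 1 percentage point. My estimates are 1.56 and 2.79, though cedar's last E, 15.4%, lies below the 30% asked.

The forecast gives 1.5 (range 1.3 to 2) and 2.6 (range 2 to 4.2), with a power of 0.6, holding that “the active catalyst builds up slowly from Q”. Mine are higher, but inside its ranges.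

The simulation gives 1.48 and 2.43.

    Q → L (k = 0.0420 h⁻¹)
    Z ⇌ L + E (K = 0.0920 M, k = 750 h⁻¹)
    2 L ⇌ D (K = 6.50 × 10⁵ M⁻¹, k = 74000 M⁻¹ h⁻¹)
    J + L ⇌ Z (K = 2300 M⁻¹, k = 1.50 × 10⁶ M⁻¹ h⁻¹)

Taken from these answers, the loading exponent is 0.566 for doubled Q and 0.550 at 0.1 mol%, against my 0.638. At 30% conversion, Z holds 34.1% of the catalyst charged in the flask and 16.5% at 0.1 mol%, so a charge 5.00 times larger carries 2.43 times the Z, beside a rate factor of 2.43.

The data stem from a simulated flask from invented constants.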